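**Strategy.** Everything rests on disconnecting the C5–C6 bond of the benzene ring. The 1,3,5-oxygenated carbocycle (O on C5, C7 and C8a, aroyl on C6) is an isomer of a 7-aroylmethyl 2-pyrone whose 4-oxygen is already O1 of the fused dimethylpyran ring. In one operation, methoxide opens the lactone and a Claisen closure rebuilds the six carbons as the aromatic ring, setting both chelated phenols and the C6 ketone with the pyran ring in place. The precursor is the pyrano[4,3-b]pyran-5-one from triacetic acid lactone and prenal, acylated on its 7-methyl group by an O-allyl 3-hydroxybenzoate; the allyl ether is kept until C8 has been prenylated.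

Key step: step 4

Remark: the 3-hydroxyl of the benzoyl ring is carried as its allyl ether from step 2 to step 6, because a free phenol there would compete for prenyl bromide; compounds 8 and 10 are therefore the O-allyl forms of the pyranopyranone precursor and the chromenyl ketone, with unchanged skeletons (chromene numbering O1, C2 … C8a is used for the products).

Step 1
Reactants: 1 4-hydroxy-6-methyl-2H-pyran-2-one; 2 3-methylbut-2-enal
Product: 4 2,2,7-trimethyl-2H,5H-pyrano[4,3-b]pyran-5-one, via Knoevenagel 1-oxatriene 3 (not isolated)
Conditions: piperidine (0.2 equiv), AcOH (0.2 equiv), EtOAc, 80 °C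
Reagents that add atoms: none
Why: Amine-catalysed Knoevenagel condensation at C3 of the pyrone gives 1-oxatriene 3, which closes through the C4 oxygen by oxa-6π electrocyclisation (formal [3+3] annulation) to the 2H-pyran, and the gem-dimethyl terminus leaves no stereocenter.

Step 2
Reactants: 5 methyl 3-hydroxybenzoate
Product: 6 methyl 3-(prop-2-en-1-yloxy)benzoate
Conditions: allyl bromide (1.2 equiv), K2CO3 (1.5 equiv), acetone, reflux
Reagents that add atoms: allyl bromide (3-bromoprop-1-ene), C=CCBr
Why: Williamson etherification of the phenoxide with a reactive allylic bromide is reliable and leaves the methyl ester untouched, and the allyl ether later withstands amide base, methoxide and hydroxide.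

Step 3
Reactants: 4 2,2,7-trimethyl-2H,5H-pyrano[4,3-b]pyran-5-one; 6 methyl 3-(prop-2-en-1-yloxy)benzoate
Product: 8 2,2-dimethyl-7-{2-oxo-2-[3-(prop-2-en-1-yloxy)phenyl]ethyl}-2H,5H-pyrano[4,3-b]pyran-5-one, via lithiated pyranopyranone 7 (not isolated)
Conditions: LiN(i-Pr)2 (commercial solution, 2.2 equiv), THF, −78 °C; then 6 (1.0 equiv), −78 to −20 °C; 1 M HCl quench
Reagents that add atoms: none
Why: LiN(i-Pr)2 removes a proton from the 7-methyl group, the vinylogous α-position of the lactone and the only acidic site because C4a carries no hydrogen, and the resulting extended enolate 7 is C-acylated by the non-enolisable ester in a crossed Claisen condensation, the second equivalent of base holding the more acidic β-keto pyrone as its enolate until the acid quench.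

Step 4
Reactants: 8 2,2-dimethyl-7-{2-oxo-2-[3-(prop-2-en-1-yloxy)phenyl]ethyl}-2H,5H-pyrano[4,3-b]pyran-5-one
Product: 10 (5,7-dihydroxy-2,2-dimethyl-2H-chromen-6-yl)[3-(prop-2-en-1-yloxy)phenyl]methanone, via ring-opened methyl ester 9 (not isolated)
Conditions: Mg(OMe)2 (commercial solution, 4 equiv), MeOH, reflux; then cold 1 M HCl
Reagents that add atoms: none
Why: Methoxide adds to the lactone carbonyl C5 and the pyrone ring opens to methyl ester 9, whose side-chain 1,3-diketone is held as its MeOMg diketonate chelate. The chelated carbon between the two ketones then attacks the ester carbonyl in a Dieckmann-type Claisen condensation, a 6-exo-trig closure that forms C5–C6 and the carbocycle, and loss of methoxide with enolisation of both ring ketones gives the benzene ring, so the step is a net isomerisation. The closest known reaction type is the Mg(OMe)2-induced isomerisation of 6-(2-oxoalkyl)-2-pyrones bearing a 4-hydroxy or 4-alkoxy group into acylphloroglucinols. No stereocenter is formed. The selectivity required is Claisen C-acylation rather than aldol closure or retro-Claisen cleavage of the diketone: the aldol mode would need the fully substituted, push-pull C4a as nucleophile and could not aromatise, while chelation to magnesium keeps the diketone intact and places its central carbon next to the ester. Because O1 is already bonded to C8a before the ring is made, the aroyl group can only appear at C6, para to the pyran oxygen, and the allyl ether and the C3=C4 double bond are spectators.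

Step 5
Reactants: 10 (5,7-dihydroxy-2,2-dimethyl-2H-chromen-6-yl)[3-(prop-2-en-1-yloxy)phenyl]methanone; 11 prenyl bromide (1-bromo-3-methylbut-2-ene)
Product: 12 [5,7-dihydroxy-2,2-dimethyl-8-(3-methylbut-2-en-1-yl)-2H-chromen-6-yl][3-(prop-2-en-1-yloxy)phenyl]methanone
Conditions: 11 (1.1 equiv), 10% aq. KOH, 0 °C to rt
Reagents that add atoms: none
Why: In aqueous alkali the phloroglucinol-type phenoxide is hydrated at oxygen and reacts as a carbon nucleophile, so SN2 attack on prenyl bromide followed by re-aromatisation (Friedel–Crafts-type C-alkylation of a phenoxide) puts the prenyl group on C8, the only ring carbon that still bears hydrogen, while the allyl-capped benzoyl ring offers no competing phenoxide.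

Step 6
Reactants: 12 [5,7-dihydroxy-2,2-dimethyl-8-(3-methylbut-2-en-1-yl)-2H-chromen-6-yl][3-(prop-2-en-1-yloxy)phenyl]methanone
Product: 13 [5,7-dihydroxy-2,2-dimethyl-8-(3-methylbut-2-en-1-yl)-2H-chromen-6-yl](3-hydroxyphenyl)methanone
Conditions: Pd(PPh3)4 (5 mol%), morpholine (5 equiv), THF, rt
Reagents that add atoms: none
Why: Zerovalent palladium ionises only the aryl allyl ether to a π-allyl complex that morpholine intercepts (Tsuji–Trost deallylation), conditions that are neutral, run at room temperature and touch neither the C-prenyl group, the chromene double bond nor the chelated phenols.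

**Compound list**

1 | 4-hydroxy-6-methyl-2H-pyran-2-one (triacetic acid lactone) | CC1=CC(O)=CC(=O)O1 | starting material
2 | 3-methylbut-2-enal (prenal) | CC(C)=CC=O | starting material
3 | (3E)-6-methyl-3-(3-methylbut-2-en-1-ylidene)-2H-pyran-2,4(3H)-dione, the 1-oxatriene with the dienyl arm cis to the C4 carbonyl; formed in the flask in step 1 | CC1=CC(=O)/C(=C\C=C(C)C)C(=O)O1 | intermediate
4 | 2,2,7-trimethyl-2H,5H-pyrano[4,3-b]pyran-5-one | CC1=CC2=C(C=CC(C)(C)O2)C(=O)O1 | intermediate
5 | methyl 3-hydroxybenzoate | COC(=O)c1cccc(O)c1 | starting material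
6 | methyl 3-(prop-2-en-1-yloxy)benzoate | COC(=O)c1cccc(OCC=C)c1 | intermediate
7 | (2,2-dimethyl-5-oxo-2H,5H-pyrano[4,3-b]pyran-7-yl)methyllithium, the extended enolate of 4; formed in the flask in step 3 | [Li]CC1=CC2=C(C=CC(C)(C)O2)C(=O)O1 | intermediate
8 | 2,2-dimethyl-7-{2-oxo-2-[3-(prop-2-en-1-yloxy)phenyl]ethyl}-2H,5H-pyrano[4,3-b]pyran-5-one (key-step precursor, O-allyl form) | C=CCOc1cccc(c1)C(=O)CC1=CC2=C(C=CC(C)(C)O2)C(=O)O1 | intermediate
9 | methyl 6-{2,4-dioxo-4-[3-(prop-2-en-1-yloxy)phenyl]butyl}-2,2-dimethyl-2H-pyran-5-carboxylate, present as its MeOMg diketonate chelate; formed in the flask in step 4 | COC(=O)C1=C(CC(=O)CC(=O)c2cccc(OCC=C)c2)OC(C)(C)C=C1 | intermediate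
10 | (5,7-dihydroxy-2,2-dimethyl-2H-chromen-6-yl)[3-(prop-2-en-1-yloxy)phenyl]methanone (key-step product, O-allyl form) | C=CCOc1cccc(c1)C(=O)c1c(O)cc2OC(C)(C)C=Cc2c1O | intermediate
11 | prenyl bromide (1-bromo-3-methylbut-2-ene) | CC(C)=CCBr | starting material
12 | [5,7-dihydroxy-2,2-dimethyl-8-(3-methylbut-2-en-1-yl)-2H-chromen-6-yl][3-(prop-2-en-1-yloxy)phenyl]methanone | C=CCOc1cccc(c1)C(=O)c1c(O)c(CC=C(C)C)c2OC(C)(C)C=Cc2c1O | intermediate
13 | [5,7-dihydroxy-2,2-dimethyl-8-(3-methylbut-2-en-1-yl)-2H-chromen-6-yl](3-hydroxyphenyl)methanone (CNP0424359.0, achiral) | CC(C)=CCc1c(O)c(C(=O)c2cccc(O)c2)c(O)c2c1OC(C)(C)C=C2 | target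

**Step count**

Total steps: 6. Longest linear sequence: 5 (steps 1, 3, 4, 5, 6).

**Steps most likely to fail**

Step 4 (key step). The ring-opened ester may return to the lactone faster than it is C-acylated, since its ester is a deactivated β-alkoxyacrylate. Methoxide may also cleave the 1,3-diketone by retro-Claisen fragmentation, or the 2H-pyran may open reversibly by retro-6π electrocyclisation and erode the regiochemistry. The fallback aromatises first and builds the pyran afterwards; it sets out from 1 and 6 and comes back at 10. The dianion of 1 (LiN(i-Pr)2, 3.2 equiv, THF, −78 to 0 °C) is acylated at its 6-methyl group by 6 to give 4-hydroxy-6-{2-oxo-2-[3-(prop-2-en-1-yloxy)phenyl]ethyl}-2H-pyran-2-one F1. Mg(OMe)2 in refluxing MeOH should then convert this unfused 4-hydroxypyrone, the substrate class for which the pyrone-to-phloroglucinol isomerisation is best established, into [3-(prop-2-en-1-yloxy)phenyl](2,4,6-trihydroxyphenyl)methanone F2. Condensation of F2 with 2 (ethylenediammonium diacetate, toluene, reflux) forms the dimethylpyran ring by Knoevenagel condensation and oxa-6π closure and rejoins the route at 10. Closure through the chelated oxygen ortho to the ketone can compete, so a chromatographic separation is expected; this is why the regiospecific main route is preferred.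

Step 5. Alkylation may occur on oxygen instead of carbon, a second alkylation at C8 may destroy aromaticity, and the bromide may hydrolyse before it is consumed. The fallback delivers the prenyl group intramolecularly; it sets out from 10 and comes back at 12. The less hindered 7-hydroxyl (the 5-hydroxyl lies peri to C4–H) is etherified with 3-chloro-3-methylbut-1-yne (CuCl2 cat., DBU, MeCN, 0 °C) to give {5-hydroxy-2,2-dimethyl-7-[(2-methylbut-3-yn-2-yl)oxy]-2H-chromen-6-yl}[3-(prop-2-en-1-yloxy)phenyl]methanone F3. Semi-hydrogenation (H2, Pd/CaCO3 poisoned with Pb(OAc)2, quinoline, EtOAc) should give {5-hydroxy-2,2-dimethyl-7-[(2-methylbut-3-en-2-yl)oxy]-2H-chromen-6-yl}[3-(prop-2-en-1-yloxy)phenyl]methanone F4. Heating in toluene at 110 °C triggers the aromatic Claisen rearrangement to C8, the only free ortho position, and returns the route at 12. The simple allyl aryl ether on the benzoyl ring needs a far higher temperature for its own rearrangement and should stay in place.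

Step 3. Proton transfer from the more acidic product to unreacted carbanion may stall conversion, a second carbanion may add to the new ketone, or the amide base may attack the lactone. The fallback is aldol addition followed by oxidation, which needs one equivalent of base and gives a non-acidic adduct; it sets out from 4 and comes back at 8. Lithiated species 7 (LiN(i-Pr)2, 1.1 equiv, THF, −78 °C) adds to 3-(prop-2-en-1-yloxy)benzaldehyde F5, prepared from commercial 3-hydroxybenzaldehyde under the conditions of step 2. This gives racemic 7-{2-hydroxy-2-[3-(prop-2-en-1-yloxy)phenyl]ethyl}-2,2-dimethyl-2H,5H-pyrano[4,3-b]pyran-5-one F6. Oxidation of the benzylic alcohol (activated MnO2, CH2Cl2, rt, or a Swern oxidation) removes the stereocenter and returns the route at 8.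

**Further compounds**

F1 | step 4 | 4-hydroxy-6-{2-oxo-2-[3-(prop-2-en-1-yloxy)phenyl]ethyl}-2H-pyran-2-one | C=CCOc1cccc(c1)C(=O)CC1=CC(O)=CC(=O)O1
F2 | step 4 | [3-(prop-2-en-1-yloxy)phenyl](2,4,6-trihydroxyphenyl)methanone | C=CCOc1cccc(c1)C(=O)c1c(O)cc(O)cc1O
F3 | step 5 | {5-hydroxy-2,2-dimethyl-7-[(2-methylbut-3-yn-2-yl)oxy]-2H-chromen-6-yl}[3-(prop-2-en-1-yloxy)phenyl]methanone | C=CCOc1cccc(c1)C(=O)c1c(OC(C)(C)C#C)cc2OC(C)(C)C=Cc2c1O
F4 | step 5 | {5-hydroxy-2,2-dimethyl-7-[(2-methylbut-3-en-2-yl)oxy]-2H-chromen-6-yl}[3-(prop-2-en-1-yloxy)phenyl]methanone | C=CCOc1cccc(c1)C(=O)c1c(OC(C)(C)C=C)cc2OC(C)(C)C=Cc2c1O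
F5 | step 3 | 3-(prop-2-en-1-yloxy)benzaldehyde | C=CCOc1cccc(C=O)c1
F6 | step 3 | racemic 7-{2-hydroxy-2-[3-(prop-2-en-1-yloxy)phenyl]ethyl}-2,2-dimethyl-2H,5H-pyrano[4,3-b]pyran-5-one | C=CCOc1cccc(c1)C(O)CC1=CC2=C(C=CC(C)(C)O2)C(=O)O1
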